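Remark on the chemistry: the 1,3-diketones 3, 4 and 5 are drawn and named as diketo tautomers, although they should exist largely as hydrogen-bonded enols. Both starting materials are taken to be commercial.

## Analysis of the target

The target 8 is a flavone: ring A is fused to the 4-pyranone ring C, and ring B is attached at C2. It has no stereocentre, and the C2–C1' axis, although flanked by the 2'-methoxy and 6'-hydroxy groups, should rotate freely past O1 and C3–H, so no stereochemical relationship has to be set. Ring A carries a hydroxyl at C5 and methoxy groups at C6 and C7; ring B carries methoxy groups at C2', C3' and C4' and a hydroxyl at C6'; only C8 and C5' remain as aromatic C–H. The sensitive features are the two very electron-rich rings (easily oxidised), the pyranone (opened by strong base) and the methyl ethers at C5, C6 and C3', which a Lewis acid removes most easily. The difficulty lies in the oxygen pattern: two phenols must be distinguished from five methyl ethers, and ring B is substituted at both positions ortho to C1', which normally demands a fully oxygenated, protected building block. The plan rests on what appears when ring C is opened at O1–C2: the bridge C2–C3–C4 then carries two identically substituted aryl groups, with C5, C6, C7, C8 and C8a of ring A matching C2', C3', C4', C5' and C6' of ring B. In each ring the oxygen that is not a methyl ether (O1 on C8a, the hydroxyl on C6') sits on the one carbon ortho to the bridge that a 2,3,4-trimethoxyphenyl group leaves free. The remaining difference, hydroxyl at C5 against methoxy at C2', lies peri to the C4 carbonyl and can be settled by chelation at the end.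

## Retrosynthetic reasoning

**From 8 to 6 (O–CH3 at C5).** The free 5-hydroxyl is traced back to a methyl ether, giving the flavone 6. This is the only one of the six methyl ethers of 6 that lies peri to the C4 carbonyl, so a chelating Lewis acid can single it out. The gain is that both rings of 6 now carry the same 2,3,4-trimethoxy pattern plus one further oxygen. The forward step must cleave one methyl ether out of six and leave the free 6'-phenol untouched; it passes through the boron derivative 7.

**From 6 to 5 (O1–C2 of ring C).** Cutting O1–C2 with formal addition of water opens the pyranone to the bis(hydroxyaryl) 1,3-diketone 5. This cut is preferred over a C–C disconnection of ring C because it exposes the equivalence of the two aryl groups. As the two halves of 5 are identical, ring closure from either phenol onto either carbonyl leads to the same flavone, so there is no regiochemical question. The forward reaction is an acid cyclodehydration.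

**From 5 to 3 (C8a–O and C6'–O).** The two aryl C–O bonds ortho to the carbonyl groups are replaced by C–H, giving the symmetric diketone 3. These are the only C–O bonds in the molecule that a ketone can direct a metal to form, and in 3 each ring offers exactly one ortho C–H bond, the other ortho position being methoxylated. The gain is large: both rings come from the cheap 2,3,4-trimethoxyphenyl pattern, no ring needs a pre-installed, protected phenol, and both oxygens enter in one operation. The forward reaction must oxygenate two aryl C–H bonds through the bis(trifluoroacetate) 4 while sparing the central methylene and the electron-rich rings.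

**From 3 to 1 and 2 (central C–C(=O) bond).** Cutting one bond between the central carbon and a carbonyl carbon gives the methyl ketone 1 and the ester 2, which share the same aryl group. A crossed Claisen condensation is the forward reaction; the ester cannot enolise, so only one product is possible. The precursor of the key step is thus one step from commercial materials, and the risk of the route sits in the C–H oxygenation.

## Alternatives that were turned down

**Alternative 1:** Ring C is disconnected at O1–C2 and C3–C4 as a hetero-Diels–Alder adduct. The diene is the ortho-quinone methide derived from the salicylaldehyde A2 (6-hydroxy-2,3,4-trimethoxybenzaldehyde); the dienophile is the ring B styrene A3 (1-(benzyloxy)-2-ethenyl-3,4,5-trimethoxybenzene). In the forward key step A2 would be activated with acid and an orthoester, and the quinone methide would add across the vinyl group of A3 to give the cis 4-methoxyflavan A1.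
- For it: the polarity of both partners fixes the regiochemistry, every reaction type has precedent, and A3 can be made from A2, so this plan also uses the equivalence of the two rings. On reliability of the bond-forming step it is stronger than the chosen plan.
- Against it: A1 has two stereocentres that are made only to be destroyed. C4 must be raised from ether to ketone and C2=C3 introduced (ether hydrolysis, oxidation, dehydrogenation), followed by debenzylation and the same 5-O-demethylation. The styrene in A3 is ortho,ortho-disubstituted, so it is twisted out of conjugation and hindered toward cycloaddition. Both phenolic oxygens must already be present in A2, and one must be protected.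
- Comparison: the chosen plan gives up that certainty, but offers four steps from 1 and 2, no protecting group and no correction of the oxidation level of ring C.

**Alternative 2:** Only the C6'–O bond is disconnected, the oxygen being delivered from a carboxyl group at C3. In the forward key step the flavone-3-carboxylic acid A5 (5,6,7-trimethoxy-4-oxo-2-(2,3,4-trimethoxyphenyl)-4H-chromene-3-carboxylic acid) would be oxidised at a carbon anode, so that a carboxyl oxygen attacks C6' and closes the six-membered lactone A4.
- For it: the tether allows only C6' (or, less favourably, ipso attack at the methoxylated C2') to be reached, the oxidant is electric current, and the closest analogy, dehydrogenative lactonisation of biaryl carboxylic acids, is established. On site control and freedom from metal catalysts it is as strong as or stronger than the chosen plan.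
- Against it: it makes only one of the two phenolic C–O bonds, so ring A must still come from a pre-oxygenated hydroxy ketone. A5 has to be assembled and the carboxyl later removed by lactone opening and decarboxylation, and base strong enough to open the lactone also threatens the pyranone. The hexamethoxylated flavone is likely to be oxidised at the anode at several positions, and the 5-O-demethylation still follows.
- Comparison: the chosen plan installs both oxygens in one step on a precursor made in one step, and needs no tether to be put on and taken off.

**Alternative 3:** Ring A is disconnected at C4a–C5 and built on a preformed 2-aryl-4-pyranone. In the forward key step the β-keto ester A7 (methyl 4-{6-[6-(benzyloxy)-2,3,4-trimethoxyphenyl]-4-oxo-4H-pyran-2-yl}-2-methoxy-3-oxobutanoate) would be treated with base, the pyranone carbon that becomes C4a would attack the ester carbonyl, and enolisation would aromatise ring A to the 5,7-dihydroxy-6-methoxyflavone A6.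
- For it: the folding resembles polyketide biosynthesis, the 5-hydroxyl appears free without any ether cleavage, and the 7-hydroxyl of A6 can be methylated selectively because the 5-hydroxyl is chelated. In avoiding both a Lewis acid demethylation and an oxidation of electron-rich rings it is stronger than the chosen plan.
- Against it: A7 is a long way from commercial materials. It has two more acidic positions in its side chain than the ring carbon that must act as the nucleophile, so O-acylation and base-induced opening of the pyranone compete. Ring B with its 6'-oxygen must still be brought in as a finished, benzyl-protected unit, so the hard part of ring B is not solved, and methylation and debenzylation follow.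
- Comparison: the chosen plan is several times shorter and draws both rings from one inexpensive aryl pattern.

Key step: step 2

## Route

Step 1
Reactants: 1 1-(2,3,4-trimethoxyphenyl)ethanone; 2 methyl 2,3,4-trimethoxybenzoate
Product: 3 1,3-bis(2,3,4-trimethoxyphenyl)propane-1,3-dione
Conditions: NaH (2.5 equiv), THF, reflux; then 1 M HCl, 0 °C
Reagents that add atoms: none
Why: Crossed Claisen condensation: ester 2 has no α-hydrogen and can act only as the acceptor, and the product is held as its sodium enolate, which draws the equilibrium forward until acidification releases 3.

Step 2
Reactants: 3 1,3-bis(2,3,4-trimethoxyphenyl)propane-1,3-dione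
Product: 5 1,3-bis(6-hydroxy-2,3,4-trimethoxyphenyl)propane-1,3-dione, via bis(trifluoroacetate) ester 4 (not isolated)
Conditions: [RuCl2(p-cymene)]2 (5 mol %), K2S2O8 (2.4 equiv, in portions), CF3CO2H/(CF3CO)2O, 80 °C; then H2O, rt
Reagents that add atoms: trifluoroacetic acid, OC(=O)C(F)(F)F (a carboxylate oxygen becomes each phenolic oxygen; the trifluoroacetyl groups of 4 are lost on work-up)
Why: Proposed new method: the closest known reaction type is the ketone-directed ortho C–H hydroxylation of simple aryl ketones by divalent ruthenium or divalent palladium carboxylates with a persulfate or trivalent iodine oxidant in CF3CO2H/(CF3CO)2O, which has not been shown on a 1,3-diketone or twice in one molecule. [RuCl2(p-cymene)]2 should exchange chloride for trifluoroacetate, bind the outward lone pair of a carbonyl oxygen of 3 and cleave the C6–H bond of the attached ring by carboxylate-assisted concerted metalation–deprotonation to a five-membered ruthenacycle; K2S2O8 should oxidise this to a tetravalent ruthenium trifluoroacetate, and C–O reductive elimination should release the aryl trifluoroacetate and divalent ruthenium, the cycle then repeating on the second ring to give 4. Because the enol of 3 passes its proton quickly between the two oxygens, each ring in turn is attached to a true carbonyl group, so one catalyst system should serve both sites. Site selectivity is secured by the substrate alone: C6 is the only C–H ortho to each carbonyl, C2 carries a methoxy group, and C5–H cannot be reached through a five-membered metallacycle. The chemoselectivity needed is oxidation of two aryl C–H bonds in preference to the central methylene and the electron-rich rings; a difluoroboron chelate would shield the central carbon but would also occupy the oxygen lone pairs that must steer the metal, so the free diketone is used and the protection is sought in the reagents: the strong acid keeps the diketone un-ionised, K2S2O8 is chosen over trivalent iodine oxidants (which attack enols of 1,3-dicarbonyl compounds) and is added in portions, and (CF3CO)2O may hold part of the enol as its less nucleophilic trifluoroacetate. The same anhydride keeps each new phenol acylated as in 4, which lowers the electron density of the ring against over-oxidation and prevents early closure to a flavone that would remove the directing carbonyl of the second ring. No ring is closed and no stereocentre is formed; water hydrolyses 4 to 5, whose phenols are then hydrogen-bonded to the carbonyl groups.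

Step 3
Reactants: 5 1,3-bis(6-hydroxy-2,3,4-trimethoxyphenyl)propane-1,3-dione
Product: 6 2-(6-hydroxy-2,3,4-trimethoxyphenyl)-5,6,7-trimethoxy-4H-chromen-4-one
Conditions: H2SO4 (cat.), AcOH, 90 °C
Reagents that add atoms: none
Why: Acid-catalysed cyclodehydration of a 2-hydroxyaryl 1,3-diketone, the closing stage of the Baker–Venkataraman flavone synthesis: a phenol oxygen adds to the protonated distal carbonyl (6-exo-trig) and water is lost to give the conjugated pyranone. Because the two halves of 5 are identical, either phenol on either carbonyl gives the same flavone 6, and the second phenol cannot close a ring because the C2=C3 double bond holds it away from C4.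

Step 4
Reactants: 6 2-(6-hydroxy-2,3,4-trimethoxyphenyl)-5,6,7-trimethoxy-4H-chromen-4-one
Product: 8 5,6'-dihydroxy-6,7,2',3',4'-pentamethoxyflavone, via 5-O,6'-O-bis(dichloroboryl) derivative 7 (not isolated)
Conditions: BCl3 (2.5 equiv), CH2Cl2, −78 → 0 °C; then 1 M HCl, rt
Reagents that add atoms: boron trichloride, ClB(Cl)Cl (boron and chlorine are held only in intermediate 7 and are absent from 8)
Why: Chelation-controlled Lewis acid ether cleavage: boron bound to the C4 carbonyl oxygen reaches only the peri 5-methoxy oxygen, whose methyl group chloride then removes in an SN2 step, while the other five methyl ethers have no carbonyl neighbour; one further equivalent is taken up by the 6'-phenol. Aqueous acid hydrolyses the boron–oxygen bonds of 7 and releases 8.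

## Compound list

1 | 1-(2,3,4-trimethoxyphenyl)ethanone | CC(=O)c1ccc(OC)c(OC)c1OC | starting material
2 | methyl 2,3,4-trimethoxybenzoate | COC(=O)c1ccc(OC)c(OC)c1OC | starting material
3 | 1,3-bis(2,3,4-trimethoxyphenyl)propane-1,3-dione | COc1ccc(C(=O)CC(=O)c2ccc(OC)c(OC)c2OC)c(OC)c1OC | intermediate
4 | 1,3-bis[2,3,4-trimethoxy-6-(trifluoroacetoxy)phenyl]propane-1,3-dione | COc1cc(OC(=O)C(F)(F)F)c(C(=O)CC(=O)c2c(OC(=O)C(F)(F)F)cc(OC)c(OC)c2OC)c(OC)c1OC | intermediate (not isolated)
5 | 1,3-bis(6-hydroxy-2,3,4-trimethoxyphenyl)propane-1,3-dione | COc1cc(O)c(C(=O)CC(=O)c2c(O)cc(OC)c(OC)c2OC)c(OC)c1OC | intermediate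
6 | 2-(6-hydroxy-2,3,4-trimethoxyphenyl)-5,6,7-trimethoxy-4H-chromen-4-one (6'-hydroxy-5,6,7,2',3',4'-hexamethoxyflavone) | COc1cc(O)c(-c2cc(=O)c3c(OC)c(OC)c(OC)cc3o2)c(OC)c1OC | intermediate
7 | 5-[(dichloroboranyl)oxy]-2-{6-[(dichloroboranyl)oxy]-2,3,4-trimethoxyphenyl}-6,7-dimethoxy-4H-chromen-4-one, the C4 carbonyl oxygen coordinated to the boron on O5 | COc1cc(OB(Cl)Cl)c(-c2cc(=O)c3c(OB(Cl)Cl)c(OC)c(OC)cc3o2)c(OC)c1OC | intermediate (not isolated)
8 | 5,6'-dihydroxy-6,7,2',3',4'-pentamethoxyflavone | COc1cc(O)c(-c2cc(=O)c3c(O)c(OC)c(OC)cc3o2)c(OC)c1OC | target

## Step count and least certain steps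

Total: 4 steps. Longest linear sequence: 4 steps (from 1 or from 2; the two starting materials meet in step 1).

**Step 2 (key step, proposed new method).** The most likely failure is loss of chemoselectivity: the oxidant or radicals derived from it may attack the central methylene of the diketone (oxygenation or cleavage of the chain) or oxidise the trimethoxylated rings. The catalyst may also be held back as an O,O-bound diketonate, so that the reaction stalls after the first oxygenation.

The fallback moves the oxygenation in front of the condensation, where it falls within the established class of simple aryl ketones and benzoates.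
- Ketone 1 is treated with [RuCl2(p-cymene)]2 and K2S2O8 in CF3CO2H/(CF3CO)2O to give 2-acetyl-3,4,5-trimethoxyphenyl trifluoroacetate F1, hydrolysed on aqueous work-up to 1-(6-hydroxy-2,3,4-trimethoxyphenyl)ethanone F2.
- Ester 2 is treated in the same way (ester-directed variant) to give methyl 2,3,4-trimethoxy-6-(trifluoroacetoxy)benzoate F3 and then methyl 6-hydroxy-2,3,4-trimethoxybenzoate F4, which is benzylated (BnBr, K2CO3, DMF) to methyl 6-(benzyloxy)-2,3,4-trimethoxybenzoate F5.
- The dianion of F2 (LiN(SiMe3)2, 3 equiv, THF, −78 °C to rt) is condensed with F5 to give 1-[6-(benzyloxy)-2,3,4-trimethoxyphenyl]-3-(6-hydroxy-2,3,4-trimethoxyphenyl)propane-1,3-dione F6.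
- Hydrogenolysis (H2, Pd/C, EtOAc) returns to the route at 5.

The price is four extra operations, a benzyl group and a Claisen condensation onto a 2,6-disubstituted ester, which should be slow.

**Step 4.** The free 6'-phenol consumes one equivalent of BCl3, so an excess is unavoidable. That excess may erode site selectivity, with cleavage continuing at the 6-methoxy group next to the new chelate or at the flanked 3'-methoxy group of ring B.

The fallback removes the phenol from play so that the Lewis acid can be metered to the single chelating site.
- Flavone 6 is acetylated (Ac2O, pyridine) to 3,4,5-trimethoxy-2-(5,6,7-trimethoxy-4-oxo-4H-chromen-2-yl)phenyl acetate F7.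
- BCl3 (1.1 equiv, CH2Cl2, −78 to −20 °C) gives the 5-O-dichloroboryl chelate F8, hydrolysed on work-up to 2-(5-hydroxy-6,7-dimethoxy-4-oxo-4H-chromen-2-yl)-3,4,5-trimethoxyphenyl acetate F9.
- Methanolysis of the acetate (K2CO3, MeOH, rt) returns to the route at 8.

**Step 1.** The condensation is reversible, and the ortho-methoxylated, electron-rich ester is a sluggish acceptor, so self-condensation of the ketone enolate and incomplete acyl transfer may compete.

The fallback replaces the equilibrium condensation by an irreversible acylation.
- Ester 2 is saponified (LiOH, THF/H2O; then HCl) to 2,3,4-trimethoxybenzoic acid F10.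
- F10 is converted with (COCl)2 and catalytic DMF in CH2Cl2 into 2,3,4-trimethoxybenzoyl chloride F11.
- The preformed lithium enolate of 1 (LiN(SiMe3)2, 2.1 equiv, THF, −78 °C) is C-acylated with F11, returning to the route at 3.

## Further compounds

F1 | step 2 | 2-acetyl-3,4,5-trimethoxyphenyl trifluoroacetate | CC(=O)c1c(OC(=O)C(F)(F)F)cc(OC)c(OC)c1OC
F2 | step 2 | 1-(6-hydroxy-2,3,4-trimethoxyphenyl)ethanone | CC(=O)c1c(O)cc(OC)c(OC)c1OC
F3 | step 2 | methyl 2,3,4-trimethoxy-6-(trifluoroacetoxy)benzoate | COC(=O)c1c(OC(=O)C(F)(F)F)cc(OC)c(OC)c1OC
F4 | step 2 | methyl 6-hydroxy-2,3,4-trimethoxybenzoate | COC(=O)c1c(O)cc(OC)c(OC)c1OC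
F5 | step 2 | methyl 6-(benzyloxy)-2,3,4-trimethoxybenzoate | COC(=O)c1c(OCc2ccccc2)cc(OC)c(OC)c1OC
F6 | step 2 | 1-[6-(benzyloxy)-2,3,4-trimethoxyphenyl]-3-(6-hydroxy-2,3,4-trimethoxyphenyl)propane-1,3-dione | COc1cc(OCc2ccccc2)c(C(=O)CC(=O)c2c(O)cc(OC)c(OC)c2OC)c(OC)c1OC
F7 | step 4 | 3,4,5-trimethoxy-2-(5,6,7-trimethoxy-4-oxo-4H-chromen-2-yl)phenyl acetate | COc1cc(OC(C)=O)c(-c2cc(=O)c3c(OC)c(OC)c(OC)cc3o2)c(OC)c1OC
F8 | step 4 | 2-{5-[(dichloroboranyl)oxy]-6,7-dimethoxy-4-oxo-4H-chromen-2-yl}-3,4,5-trimethoxyphenyl acetate, the C4 carbonyl oxygen coordinated to boron | COc1cc(OC(C)=O)c(-c2cc(=O)c3c(OB(Cl)Cl)c(OC)c(OC)cc3o2)c(OC)c1OC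
F9 | step 4 | 2-(5-hydroxy-6,7-dimethoxy-4-oxo-4H-chromen-2-yl)-3,4,5-trimethoxyphenyl acetate | COc1cc(OC(C)=O)c(-c2cc(=O)c3c(O)c(OC)c(OC)cc3o2)c(OC)c1OC
F10 | step 1 | 2,3,4-trimethoxybenzoic acid | COc1ccc(C(=O)O)c(OC)c1OC
F11 | step 1 | 2,3,4-trimethoxybenzoyl chloride | COc1ccc(C(=O)Cl)c(OC)c1OC
A1 | alternative 1 | racemic cis-2-[6-(benzyloxy)-2,3,4-trimethoxyphenyl]-4,5,6,7-tetramethoxychroman (one enantiomer drawn) | COc1cc(OCc2ccccc2)c([C@@H]2C[C@H](OC)c3c(OC)c(OC)c(OC)cc3O2)c(OC)c1OC
A2 | alternative 1 | 6-hydroxy-2,3,4-trimethoxybenzaldehyde | COc1cc(O)c(C=O)c(OC)c1OC
A3 | alternative 1 | 1-(benzyloxy)-2-ethenyl-3,4,5-trimethoxybenzene | C=Cc1c(OCc2ccccc2)cc(OC)c(OC)c1OC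
A4 | alternative 2 | hexamethoxy-6H,7H-chromeno[4,3-b]chromene-6,7-dione, the lactone joining the 6'-oxygen to the C3 carboxyl (methoxy groups at flavone positions 5, 6, 7, 2', 3' and 4') | COc1cc2oc(=O)c3c(=O)c4c(OC)c(OC)c(OC)cc4oc3c2c(OC)c1OC
A5 | alternative 2 | 5,6,7-trimethoxy-4-oxo-2-(2,3,4-trimethoxyphenyl)-4H-chromene-3-carboxylic acid | COc1ccc(-c2oc3cc(OC)c(OC)c(OC)c3c(=O)c2C(=O)O)c(OC)c1OC
A6 | alternative 3 | 2-[6-(benzyloxy)-2,3,4-trimethoxyphenyl]-5,7-dihydroxy-6-methoxy-4H-chromen-4-one | COc1cc(OCc2ccccc2)c(-c2cc(=O)c3c(O)c(OC)c(O)cc3o2)c(OC)c1OC
A7 | alternative 3 | methyl 4-{6-[6-(benzyloxy)-2,3,4-trimethoxyphenyl]-4-oxo-4H-pyran-2-yl}-2-methoxy-3-oxobutanoate | COC(=O)C(OC)C(=O)Cc1cc(=O)cc(-c2c(OCc3ccccc3)cc(OC)c(OC)c2OC)o1
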